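## Retrosynthetic overview

1. Target 20 (ring C1 = CHOAc to C6 = CH2; side chain C1' = CHBr, C2' = CH2Cl) comes from two SN2 brominations with inversion: allylic C1'–OH last, neopentyl C5–OH before it.
2. The only ring is closed late by ring-closing metathesis (C2=C3) of an acyclic diene.
3. The anti C1–OAc / C5–OH pattern comes from an Evans–Tishchenko reduction of a β-hydroxy ketone.
4. The key C6–C1 bond comes from an intermolecular boron aldol between methyl ketone 11 (C3–C6 plus the gem-dimethyl group) and chiral enal 7 (C1, C2, C1', C2').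
5. Enal 7 comes from ethyl (R)-4-chloro-3-hydroxybutanoate (Mannich α-methylenation); ketone 11 comes from prenyl bromide and acetaldehyde (Barbier allylation, oxidation).

Assumption: ethyl (R)-4-chloro-3-hydroxybutanoate (bulk chlorohydrin, >99% ee) counts as a cheap commercial starting material and supplies the C1' stereocentre and the chlorine.

## Route

Step 1
Reactants: 1 ethyl (3R)-4-chloro-3-hydroxybutanoate; 2 tert-butyldimethylsilyl chloride
Product: 3 ethyl (3R)-3-[(tert-butyldimethylsilyl)oxy]-4-chlorobutanoate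
Conditions: TBSCl, imidazole, DMF, 0 °C → rt
Reagents that add atoms: tert-butyldimethylsilyl chloride 2, CC(C)(C)[Si](C)(C)Cl
Why: Routine silyl ether formation protects the secondary hydroxyl, whose (R) configuration (future C1') is bought in and kept until step 11.

Step 2
Reactants: 3 ethyl (3R)-3-[(tert-butyldimethylsilyl)oxy]-4-chlorobutanoate
Product: 4 (3R)-3-[(tert-butyldimethylsilyl)oxy]-4-chlorobutanal
Conditions: iBu2AlH (DIBAL-H, 1.1 equiv), CH2Cl2, −78 °C; aq. potassium sodium tartrate (KNaC4H4O6)
Reagents that add atoms: none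
Why: Partial ester reduction with DIBAL-H at −78 °C stops at the tetrahedral aluminate, which gives the aldehyde on work-up while the silyl ether and the primary chloride stay inert.

Step 3
Reactants: 4 (3R)-3-[(tert-butyldimethylsilyl)oxy]-4-chlorobutanal; 5 N,N-dimethylmethyleneiminium iodide (Eschenmoser's salt)
Product: 7 (3R)-3-[(tert-butyldimethylsilyl)oxy]-4-chloro-2-methylidenebutanal, via Mannich base 6 (not isolated)
Conditions: CH2=NMe2+ I− (2.5 equiv), Et3N (5 equiv), CH2Cl2, rt, 16 h
Reagents that add atoms: N,N-dimethylmethyleneiminium iodide 5, C=[N+](C)C.[I-]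
Why: An intermolecular Mannich reaction of the aldehyde enol with the iminium salt, followed by E1cB loss of dimethylamine (Mannich α-methylenation), gives the α-methylene aldehyde without touching the β-stereocentre.

Step 4
Reactants: 8 1-bromo-3-methylbut-2-ene (prenyl bromide); 9 acetaldehyde
Product: 10 3,3-dimethylpent-4-en-2-ol (racemic)
Conditions: Zn dust, THF/sat. aq. NH4Cl, 0 °C → rt
Reagents that add atoms: acetaldehyde 9, CC=O
Why: In this zinc-mediated Barbier carbonyl allylation the prenylzinc reagent adds through its γ-carbon (SE2'), which builds the quaternary gem-dimethyl carbon next to a vinyl group; the racemic carbinol centre is erased in step 5.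

Step 5
Reactants: 10 3,3-dimethylpent-4-en-2-ol
Product: 11 3,3-dimethylpent-4-en-2-one
Conditions: (COCl)2, DMSO, CH2Cl2, −78 °C; Et3N, → 0 °C; distillation
Reagents that add atoms: none
Why: Swern oxidation converts the hindered secondary alcohol into the volatile methyl ketone, whose only enolisable position is the methyl group.

Step 6
Reactants: 7 (3R)-3-[(tert-butyldimethylsilyl)oxy]-4-chloro-2-methylidenebutanal; 11 3,3-dimethylpent-4-en-2-one; 12 (−)-B-chlorodiisopinocampheylborane
Product: 14 (6R,8R)-8-[(tert-butyldimethylsilyl)oxy]-9-chloro-6-hydroxy-3,3-dimethyl-7-methylidenenon-1-en-4-one, via enol borinate 13 (not isolated)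
Conditions: 11 (1.5 equiv), (−)-Ipc2BCl (1.7 equiv), Et3N (2.2 equiv), Et2O, 0 °C, 1 h; then 7, −78 → −20 °C, 16 h; then MeOH, pH 7 buffer (NaH2PO4/Na2HPO4), 30% H2O2, 0 °C
Reagents that add atoms: 3,3-dimethylpent-4-en-2-one 11, CC(=O)C(C)(C)C=C; (−)-B-chlorodiisopinocampheylborane 12, ClB([C@@H]1C[C@@H]2C[C@H]([C@H]1C)C2(C)C)[C@@H]1C[C@@H]2C[C@H]([C@H]1C)C2(C)C (boron and isopinocampheyl groups are present only in 13)
Why: In this boron-mediated (Paterson) aldol addition the ketone enolises only at CH3 and adds 1,2 to the enal, and the (−)-Ipc ligands direct the methyl-ketone enolate to the re face of the aldehyde to set (6R) (ring C1); the minor (6S) epimer is a diastereomer and is removed by chromatography.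

Step 7
Reactants: 14 (6R,8R)-8-[(tert-butyldimethylsilyl)oxy]-9-chloro-6-hydroxy-3,3-dimethyl-7-methylidenenon-1-en-4-one; 9 acetaldehyde
Product: 15 (4R,6R,8R)-8-[(tert-butyldimethylsilyl)oxy]-9-chloro-4-hydroxy-3,3-dimethyl-7-methylidenenon-1-en-6-yl acetate
Conditions: SmI2 (0.3 equiv), MeCHO (8 equiv), THF, −10 °C
Reagents that add atoms: acetaldehyde 9, CC=O
Why: In the Evans–Tishchenko reduction the samarium-bound hemiacetal of the C6 hydroxyl and acetaldehyde delivers hydride intramolecularly to the ketone, which sets (4R) anti to C6, places the acetate on the future C1 oxygen and leaves the neopentyl hydroxyl free.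

Step 8
Reactants: 15 (4R,6R,8R)-8-[(tert-butyldimethylsilyl)oxy]-9-chloro-4-hydroxy-3,3-dimethyl-7-methylidenenon-1-en-6-yl acetate
Product: 16 (1R,5R)-2-[(1R)-1-[(tert-butyldimethylsilyl)oxy]-2-chloroethyl]-5-hydroxy-4,4-dimethylcyclohex-2-en-1-yl acetate
Conditions: second-generation Hoveyda–Grubbs catalyst RuCl2(SIMes)(=CHC6H4-2-OiPr) (10 mol%), toluene (0.005 M), 80 °C, Ar sparge
Reagents that add atoms: none
Why: Ring-closing metathesis joins the neopentyl vinyl group and the 1,1-disubstituted alkene into the trisubstituted C2=C3 bond of the six-membered ring, helped by the gem-dimethyl effect, and touches no stereocentre.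

Step 9
Reactants: 16 (1R,5R)-2-[(1R)-1-[(tert-butyldimethylsilyl)oxy]-2-chloroethyl]-5-hydroxy-4,4-dimethylcyclohex-2-en-1-yl acetate; 17 tetrabromomethane
Product: 18 (1R,5S)-5-bromo-2-[(1R)-1-[(tert-butyldimethylsilyl)oxy]-2-chloroethyl]-4,4-dimethylcyclohex-2-en-1-yl acetate
Conditions: PPh3 (3 equiv), CBr4 (3 equiv), toluene, 0 → 60 °C
Reagents that add atoms: tetrabromomethane 17, BrC(Br)(Br)Br
Why: In the Appel reaction the alkoxyphosphonium salt of the neopentyl secondary alcohol is displaced by bromide in an SN2 step with inversion, (5R)-OH to (5S)-Br, which puts bromine cis to the acetate.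

Step 10
Reactants: 18 (1R,5S)-5-bromo-2-[(1R)-1-[(tert-butyldimethylsilyl)oxy]-2-chloroethyl]-4,4-dimethylcyclohex-2-en-1-yl acetate
Product: 19 (1R,5S)-5-bromo-2-[(1R)-2-chloro-1-hydroxyethyl]-4,4-dimethylcyclohex-2-en-1-yl acetate
Conditions: HF·pyridine, pyridine, THF, 0 °C → rt
Reagents that add atoms: none
Why: Desilylation with buffered acidic fluoride frees the allylic alcohol while avoiding the basic conditions that would close the chlorohydrin to an epoxide or move the acetate.

Step 11
Reactants: 19 (1R,5S)-5-bromo-2-[(1R)-2-chloro-1-hydroxyethyl]-4,4-dimethylcyclohex-2-en-1-yl acetate; 17 tetrabromomethane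
Product: 20 (1R,5S)-5-bromo-2-[(1S)-1-bromo-2-chloroethyl]-4,4-dimethylcyclohex-2-en-1-yl acetate
Conditions: PPh3 (1.5 equiv), CBr4 (1.5 equiv), CH2Cl2, −20 → 0 °C, 30 min
Reagents that add atoms: tetrabromomethane 17, BrC(Br)(Br)Br
Why: A low-temperature Appel reaction converts the allylic secondary alcohol by direct SN2 with inversion, (1'R)-OH to (1'S)-Br, because the competing SN2' position is a hindered neopentyl carbon.

## Compound list

1 | ethyl (3R)-4-chloro-3-hydroxybutanoate | CCOC(=O)C[C@@H](O)CCl | starting material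
2 | tert-butyldimethylsilyl chloride | CC(C)(C)[Si](C)(C)Cl | starting material
3 | ethyl (3R)-3-[(tert-butyldimethylsilyl)oxy]-4-chlorobutanoate | CCOC(=O)C[C@@H](O[Si](C)(C)C(C)(C)C)CCl | intermediate
4 | (3R)-3-[(tert-butyldimethylsilyl)oxy]-4-chlorobutanal | O=CC[C@@H](O[Si](C)(C)C(C)(C)C)CCl | intermediate
5 | N,N-dimethylmethyleneiminium iodide (Eschenmoser's salt) | C=[N+](C)C.[I-] | starting material
6 | (3R)-3-[(tert-butyldimethylsilyl)oxy]-4-chloro-2-[(dimethylamino)methyl]butanal (Mannich base, both C2 epimers) | CN(C)CC(C=O)[C@@H](O[Si](C)(C)C(C)(C)C)CCl | intermediate (not isolated)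
7 | (3R)-3-[(tert-butyldimethylsilyl)oxy]-4-chloro-2-methylidenebutanal | C=C(C=O)[C@@H](O[Si](C)(C)C(C)(C)C)CCl | intermediate
8 | 1-bromo-3-methylbut-2-ene (prenyl bromide) | CC(C)=CCBr | starting material
9 | acetaldehyde | CC=O | starting material
10 | 3,3-dimethylpent-4-en-2-ol (racemic) | CC(O)C(C)(C)C=C | intermediate
11 | 3,3-dimethylpent-4-en-2-one | CC(=O)C(C)(C)C=C | intermediate
12 | (−)-B-chlorodiisopinocampheylborane, (−)-Ipc2BCl | ClB([C@@H]1C[C@@H]2C[C@H]([C@H]1C)C2(C)C)[C@@H]1C[C@@H]2C[C@H]([C@H]1C)C2(C)C | starting material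
13 | diisopinocampheylboron enolate of 11 (enol borinate) | C=CC(C)(C)C(=C)OB([C@@H]1C[C@@H]2C[C@H]([C@H]1C)C2(C)C)[C@@H]1C[C@@H]2C[C@H]([C@H]1C)C2(C)C | intermediate (not isolated)
14 | (6R,8R)-8-[(tert-butyldimethylsilyl)oxy]-9-chloro-6-hydroxy-3,3-dimethyl-7-methylidenenon-1-en-4-one | C=CC(C)(C)C(=O)C[C@@H](O)C(=C)[C@@H](O[Si](C)(C)C(C)(C)C)CCl | intermediate
15 | (4R,6R,8R)-8-[(tert-butyldimethylsilyl)oxy]-9-chloro-4-hydroxy-3,3-dimethyl-7-methylidenenon-1-en-6-yl acetate | C=CC(C)(C)[C@H](O)C[C@@H](OC(C)=O)C(=C)[C@@H](O[Si](C)(C)C(C)(C)C)CCl | intermediate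
16 | (1R,5R)-2-[(1R)-1-[(tert-butyldimethylsilyl)oxy]-2-chloroethyl]-5-hydroxy-4,4-dimethylcyclohex-2-en-1-yl acetate | CC(=O)O[C@@H]1C[C@@H](O)C(C)(C)C=C1[C@@H](O[Si](C)(C)C(C)(C)C)CCl | intermediate
17 | tetrabromomethane | BrC(Br)(Br)Br | starting material
18 | (1R,5S)-5-bromo-2-[(1R)-1-[(tert-butyldimethylsilyl)oxy]-2-chloroethyl]-4,4-dimethylcyclohex-2-en-1-yl acetate | CC(=O)O[C@@H]1C[C@H](Br)C(C)(C)C=C1[C@@H](O[Si](C)(C)C(C)(C)C)CCl | intermediate
19 | (1R,5S)-5-bromo-2-[(1R)-2-chloro-1-hydroxyethyl]-4,4-dimethylcyclohex-2-en-1-yl acetate | CC(=O)O[C@@H]1C[C@H](Br)C(C)(C)C=C1[C@@H](O)CCl | intermediate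
20 | (1R,5S)-5-bromo-2-[(1S)-1-bromo-2-chloroethyl]-4,4-dimethylcyclohex-2-en-1-yl acetate | CC(=O)O[C@@H]1C[C@H](Br)C(C)(C)C=C1[C@H](Br)CCl | target

## Step count and weak points

Total step count: 11. Longest linear sequence: 9 steps (steps 1–3, then 6–11); steps 4 and 5 make the second fragment.

The three steps most likely to fail are step 9, step 8 and step 6.

The bromination of step 9 is the weakest point. It is an SN2 displacement at a secondary carbon flanked by a quaternary centre, so E2 to the C5=C6 alkene, methyl migration or participation of the 1,3-acetate can compete. The fallback sets out from 16 and replaces the in-situ phosphonium activation by a discrete sulfonate and a naked bromide at low temperature. Tf2O and pyridine in CH2Cl2 at −40 °C give the triflate (1R,5R)-2-[(1R)-1-[(tert-butyldimethylsilyl)oxy]-2-chloroethyl]-4,4-dimethyl-5-[(trifluoromethylsulfonyl)oxy]cyclohex-2-en-1-yl acetate F1. This is displaced with inversion by Bu4NBr in toluene at −20 °C → rt, and the route is rejoined at 18.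

The ring closure of step 8 must join a vinyl group on a quaternary carbon to a 1,1-disubstituted alkene flanked by two branched carbons, so initiation and closure may be slow. The fallback sets out from 14 and closes the ring one step earlier, where the free allylic hydroxyl accelerates metathesis and the ketone carbon relieves crowding next to the quaternary centre. The same ruthenium catalyst gives (5R)-4-[(1R)-1-[(tert-butyldimethylsilyl)oxy]-2-chloroethyl]-5-hydroxy-2,2-dimethylcyclohex-3-en-1-one F2. The Evans–Tishchenko reduction (SmI2, MeCHO, THF, −10 °C) is then run on the ring, where hydride delivery from the hemiacetal on the ring hydroxyl across the ring gives the trans acetate-alcohol. The route is rejoined at 16.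

In the fragment union of step 6, the facial selectivity rests on reagent control against an unknown bias of the chiral enal, so the diastereomer ratio may be poor. The fallback sets out from 7 and 11 and makes the union stereoconvergent. The lithium enolate of 11 (LiN(iPr)2, THF, −78 °C) adds to 7 to give 14 together with its epimer (6S,8R)-8-[(tert-butyldimethylsilyl)oxy]-9-chloro-6-hydroxy-3,3-dimethyl-7-methylidenenon-1-en-4-one F3, and the two are separated. 14 goes on through step 7. F3 is reduced syn-selectively (Narasaka–Prasad: Et2BOMe, NaBH4, THF/MeOH, −78 °C) to (4R,6S,8R)-8-[(tert-butyldimethylsilyl)oxy]-9-chloro-3,3-dimethyl-7-methylidenenon-1-ene-4,6-diol F4. A Mitsunobu reaction with acetic acid (PPh3, DIAD, toluene, 0 °C) then reacts only at the allylic C6 carbinol (the neopentyl hydroxyl is inert), inverts it and installs the acetate. The route is rejoined at 15.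

## Further compounds

F1 | step 9 | (1R,5R)-2-[(1R)-1-[(tert-butyldimethylsilyl)oxy]-2-chloroethyl]-4,4-dimethyl-5-[(trifluoromethylsulfonyl)oxy]cyclohex-2-en-1-yl acetate | CC(=O)O[C@@H]1C[C@@H](OS(=O)(=O)C(F)(F)F)C(C)(C)C=C1[C@@H](O[Si](C)(C)C(C)(C)C)CCl
F2 | step 8 | (5R)-4-[(1R)-1-[(tert-butyldimethylsilyl)oxy]-2-chloroethyl]-5-hydroxy-2,2-dimethylcyclohex-3-en-1-one | O[C@@H]1CC(=O)C(C)(C)C=C1[C@@H](O[Si](C)(C)C(C)(C)C)CCl
F3 | step 6 | (6S,8R)-8-[(tert-butyldimethylsilyl)oxy]-9-chloro-6-hydroxy-3,3-dimethyl-7-methylidenenon-1-en-4-one | C=CC(C)(C)C(=O)C[C@H](O)C(=C)[C@@H](O[Si](C)(C)C(C)(C)C)CCl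
F4 | step 6 | (4R,6S,8R)-8-[(tert-butyldimethylsilyl)oxy]-9-chloro-3,3-dimethyl-7-methylidenenon-1-ene-4,6-diol | C=CC(C)(C)[C@H](O)C[C@H](O)C(=C)[C@@H](O[Si](C)(C)C(C)(C)C)CCl
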